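The route rests on cutting the C2–C3 bond of the dioxane ring (O1–C2–C3–O4). It exploits two features: C2 is α to the CH2OH carbon, a latent aldehyde, and C3 is an α-oxy benzylic carbon on the trimethoxyphenyl ring, so both are plain C–H positions in the precursor, lactol 7. There, the middle oxygen (O1) of a pyrogallol ring A carries a masked OCH2CHO arm, tied as a lactol to the future C8 phenol, and O4 carries a 3,4,5-trimethoxybenzyl group. In one operation DDQ turns the benzylic C–H into an oxocarbenium ion and a chiral amine delivers the aldehyde α-carbon to it, closing the ring and setting both stereocentres.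

Key step: step 4

Remark: 5-bromobenzene-1,2,3-triol (1) is taken as a catalogue compound. Locants: in the 2,3-dihydro-1,4-benzodioxine products O1 is the middle oxygen of ring A, C2 carries CH2OH (or CHO) and C3 the aryl group; lactone and lactol names use their own locants.

Step 1
Reactants: 1 5-bromobenzene-1,2,3-triol; 2 methyl bromoacetate
Product: 4 7-bromo-5-hydroxy-1,4-benzodioxin-2(3H)-one, via open hydroxy ester 3 (not isolated)
Conditions: KHCO3 (1.1 equiv), 2 (1.0 equiv), DMF, 0 °C to rt; then TsOH·H2O (cat.), toluene, reflux
Reagents that add atoms: methyl bromoacetate, COC(=O)CBr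
Why: The middle hydroxyl of the pyrogallol unit is the most acidic (its phenoxide is held by two flanking O–H···O hydrogen bonds), so one equivalent of weak base should direct the Williamson O-alkylation there, and acid-catalysed lactonisation onto either of the two equivalent neighbouring phenols gives the same six-membered aryl lactone and leaves the other phenol free; no stereocentre is formed.

Step 2
Reactants: 4 7-bromo-5-hydroxy-1,4-benzodioxin-2(3H)-one; 5 (3,4,5-trimethoxyphenyl)methanol
Product: 6 7-bromo-5-[(3,4,5-trimethoxyphenyl)methoxy]-1,4-benzodioxin-2(3H)-one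
Conditions: PPh3, DIAD, THF, 0 °C to rt
Reagents that add atoms: (3,4,5-trimethoxyphenyl)methanol, COc1cc(CO)cc(OC)c1OC
Why: Mitsunobu etherification of the only free phenol with a primary benzylic alcohol runs under neutral conditions that should leave the base-sensitive aryl lactone closed; no stereocentre is formed.

Step 3
Reactants: 6 7-bromo-5-[(3,4,5-trimethoxyphenyl)methoxy]-1,4-benzodioxin-2(3H)-one
Product: 7 7-bromo-5-[(3,4,5-trimethoxyphenyl)methoxy]-2,3-dihydro-1,4-benzodioxin-2-ol (lactol, both epimers)
Conditions: i-Bu2AlH (1.1 equiv), CH2Cl2, −78 °C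
Reagents that add atoms: none
Why: Partial reduction of a lactone by i-Bu2AlH at low temperature should stop at the tetrahedral aluminate, as it does with dihydrocoumarins, and give the lactol in which the aldehyde and the future free phenol mask each other; the lactol centre forms as a mixture and is erased in step 4.

Step 4
Reactants: 7 7-bromo-5-[(3,4,5-trimethoxyphenyl)methoxy]-2,3-dihydro-1,4-benzodioxin-2-ol
Product: 10 (2S,3S)-6-bromo-2-(hydroxymethyl)-3-(3,4,5-trimethoxyphenyl)-2,3-dihydro-1,4-benzodioxin-8-ol, via oxocarbenium ion pair 8 (not isolated), via trans aldehyde 9 (not isolated)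
Conditions: DDQ (1.2 equiv), 4 Å MS, ClCH2CH2Cl (0.02 M), rt to 40 °C; then (S)-2-[diphenyl(trimethylsilyloxy)methyl]pyrrolidine (20 mol %), −20 °C; then NaBH4, MeOH, −20 to 0 °C
Reagents that add atoms: none
Why: Proposed new method: DDQ should abstract hydride from the only C–H of 7 that is both benzylic to the trimethoxyphenyl ring and α to an ether oxygen, giving the O-aryl oxocarbenium ion 8 with the aryl–O bond intact; the lactol then opens, the (S)-amine condenses with the released aldehyde and the E-enamine carbon attacks the cation, the closest known reaction type being the amine-catalysed enantioselective oxidative coupling of benzylic ethers (isochromans) with aldehydes by DDQ, here made intramolecular. The dioxane ring closes in a 6-(enolexo)-endo-trig mode, with the enamine C=C outside and the C=O+ inside the forming six-membered ring. The CH2OH-bearing carbon is set by the catalyst: its diphenyl(silyloxy)methyl group blocks one face of the anti E-enamine, so the cation adds to the other face, which gives the S centre after reduction (R in aldehyde 9 by a priority change only). The aryl-bearing carbon is set by the substrate: in the chair-like transition state the E-oxocarbenium keeps the trimethoxyphenyl group pseudo-equatorial and anti to the enamine chain, which gives the trans ring. The step needs site-selective oxidation and exclusive C-attack; these should be secured because no other C–H is doubly activated, because the lactol masks phenol and aldehyde during the oxidation, and because the lactol oxygens on the far side of ring A cannot reach the cation, while NaBH4 reduces 9 in the pot before its α-centre can epimerise.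

Step 5
Reactants: 10 (2S,3S)-6-bromo-2-(hydroxymethyl)-3-(3,4,5-trimethoxyphenyl)-2,3-dihydro-1,4-benzodioxin-8-ol; 11 3,3-diethoxyprop-1-ene
Product: 13 (2E)-3-[(2S,3S)-8-hydroxy-2-(hydroxymethyl)-3-(3,4,5-trimethoxyphenyl)-2,3-dihydro-1,4-benzodioxin-6-yl]prop-2-enal, via enal diethyl acetal 12 (not isolated)
Conditions: Pd(OAc)2 (3 mol %), n-Bu4NOAc, K2CO3, KCl, DMF, 90 °C; then 2 M HCl, rt
Reagents that add atoms: 3,3-diethoxyprop-1-ene, C=CC(OCC)OCC; water, O
Why: Heck reaction of an aryl bromide with acrolein diethyl acetal under phosphine-free ammonium-salt conditions, followed by acetal hydrolysis, is an established entry to (E)-cinnamaldehydes (E from syn insertion and syn β-hydride elimination), and the two ring stereocentres carry no acidic hydrogen and should be untouched.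

Compound list
1 | 5-bromobenzene-1,2,3-triol | Oc1cc(Br)cc(O)c1O | starting material
2 | methyl bromoacetate | COC(=O)CBr | starting material
3 | methyl 2-(4-bromo-2,6-dihydroxyphenoxy)acetate | COC(=O)COc1c(O)cc(Br)cc1O | intermediate
4 | 7-bromo-5-hydroxy-1,4-benzodioxin-2(3H)-one | O=C1COc2c(O)cc(Br)cc2O1 | intermediate
5 | (3,4,5-trimethoxyphenyl)methanol | COc1cc(CO)cc(OC)c1OC | starting material
6 | 7-bromo-5-[(3,4,5-trimethoxyphenyl)methoxy]-1,4-benzodioxin-2(3H)-one | O=C1COc2c(OCc3cc(OC)c(OC)c(OC)c3)cc(Br)cc2O1 | intermediate
7 | 7-bromo-5-[(3,4,5-trimethoxyphenyl)methoxy]-2,3-dihydro-1,4-benzodioxin-2-ol (lactol, both epimers) | OC1COc2c(OCc3cc(OC)c(OC)c(OC)c3)cc(Br)cc2O1 | intermediate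
8 | (7-bromo-2-hydroxy-2,3-dihydro-1,4-benzodioxin-5-yl)[(3,4,5-trimethoxyphenyl)methylidene]oxonium 2,3-dichloro-5,6-dicyano-4-hydroxyphenolate | COc1cc(C=[O+]c2cc(Br)cc3OC(O)COc23)cc(OC)c1OC.[O-]c1c(Cl)c(Cl)c(O)c(C#N)c1C#N | intermediate
9 | (2R,3S)-6-bromo-8-hydroxy-3-(3,4,5-trimethoxyphenyl)-2,3-dihydro-1,4-benzodioxine-2-carbaldehyde (trans) | COc1cc([C@@H]2Oc3cc(Br)cc(O)c3O[C@H]2C=O)cc(OC)c1OC | intermediate
10 | (2S,3S)-6-bromo-2-(hydroxymethyl)-3-(3,4,5-trimethoxyphenyl)-2,3-dihydro-1,4-benzodioxin-8-ol (trans) | COc1cc([C@@H]2Oc3cc(Br)cc(O)c3O[C@H]2CO)cc(OC)c1OC | intermediate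
11 | 3,3-diethoxyprop-1-ene (acrolein diethyl acetal) | C=CC(OCC)OCC | starting material
12 | (2S,3S)-6-[(1E)-3,3-diethoxyprop-1-en-1-yl]-2-(hydroxymethyl)-3-(3,4,5-trimethoxyphenyl)-2,3-dihydro-1,4-benzodioxin-8-ol | COc1cc([C@@H]2Oc3cc(/C=C/C(OCC)OCC)cc(O)c3O[C@H]2CO)cc(OC)c1OC | intermediate
13 | (2E)-3-[(2S,3S)-8-hydroxy-2-(hydroxymethyl)-3-(3,4,5-trimethoxyphenyl)-2,3-dihydro-1,4-benzodioxin-6-yl]prop-2-enal | COc1cc([C@@H]2Oc3cc(/C=C/C=O)cc(O)c3O[C@H]2CO)cc(OC)c1OC | target

Total step count: 5
Longest linear sequence: 5 steps (1 → 4 → 6 → 7 → 10 → 13)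

Steps most likely to fail

Step 4. Hydride abstraction from the benzyl aryl ether may be too slow beside oxidation of the small share of ring-opened phenol. The cation may also be hydrolysed or captured by oxygen nucleophiles before the enamine reaches it, and an uncatalysed closure through the enol would erode the facial control. The fallback replaces oxidation by ionisation of a pre-installed leaving group; it sets out from 4 and comes back at 10. 3,4,5-Trimethoxybenzaldehyde and pivaloyl chloride (ZnCl2 cat., CH2Cl2) should give chloro(3,4,5-trimethoxyphenyl)methyl 2,2-dimethylpropanoate F1, the usual 1-chloroalkyl ester from an aldehyde and an acid chloride. Phenol 4 is O-alkylated with F1 (i-Pr2NEt, MeCN, 0 °C) to [(7-bromo-2-oxo-2,3-dihydro-1,4-benzodioxin-5-yl)oxy](3,4,5-trimethoxyphenyl)methyl 2,2-dimethylpropanoate F2; the hindered pivalate disfavours acyl transfer. i-Bu2AlH (1.0 equiv, CH2Cl2, −78 °C) should reduce the far more electrophilic aryl lactone to the lactol [(7-bromo-2-hydroxy-2,3-dihydro-1,4-benzodioxin-5-yl)oxy](3,4,5-trimethoxyphenyl)methyl 2,2-dimethylpropanoate F3. Yb(OTf)3 (10 mol %) with the same (S)-amine (20 mol %) in CH2Cl2 at −20 °C then ionises the α-acyloxy ether by loss of pivalate to the cation of 8. The enamine closes the same C2–C3 bond to 9, and NaBH4/MeOH gives 10. Both halves are known reaction types: Lewis-acid ionisation of α-acyloxy ethers to oxocarbenium ions, and amine/Lewis-acid dual catalysis for the addition of aldehydes to such ions.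

Step 1. The alkylation may fail to discriminate the middle hydroxyl from the two outer ones, or may run on to bis-ethers, which would give regioisomeric lactones that are hard to separate. The fallback fixes the site in the starting material; it sets out from 2 and comes back at 4. Commercial 4-bromo-2,6-dimethoxyphenol (COc1cc(Br)cc(OC)c1O), whose only free hydroxyl is the middle one, is alkylated with 2 (K2CO3, acetone, reflux) to methyl 2-(4-bromo-2,6-dimethoxyphenoxy)acetate F4. BBr3 (CH2Cl2, −78 to 0 °C) then cleaves the two aryl methyl ethers to give 3, which is lactonised as before (TsOH·H2O, toluene, reflux) to 4.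

Step 5. Oxidative addition and insertion may be slow on the electron-rich bromophenoxide, and β-hydride elimination toward the acetal carbon may divert the alkyl-palladium intermediate to the saturated ester instead of the enal acetal. The fallback is a Suzuki–Miyaura coupling, in which alkene geometry and regiochemistry are carried by the reagent; it sets out from 10 and comes back at 12. 10 is coupled with commercial (E)-2-(3,3-diethoxyprop-1-en-1-yl)-4,4,5,5-tetramethyl-1,3,2-dioxaborolane (PdCl2(dppf), K3PO4, dioxane/H2O, 80 °C) to give 12, and the same 2 M HCl hydrolysis gives 13.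

Further compounds
F1 | step 4 | chloro(3,4,5-trimethoxyphenyl)methyl 2,2-dimethylpropanoate | COc1cc(C(Cl)OC(=O)C(C)(C)C)cc(OC)c1OC
F2 | step 4 | [(7-bromo-2-oxo-2,3-dihydro-1,4-benzodioxin-5-yl)oxy](3,4,5-trimethoxyphenyl)methyl 2,2-dimethylpropanoate | O=C1COc2c(OC(OC(=O)C(C)(C)C)c3cc(OC)c(OC)c(OC)c3)cc(Br)cc2O1
F3 | step 4 | [(7-bromo-2-hydroxy-2,3-dihydro-1,4-benzodioxin-5-yl)oxy](3,4,5-trimethoxyphenyl)methyl 2,2-dimethylpropanoate | OC1COc2c(OC(OC(=O)C(C)(C)C)c3cc(OC)c(OC)c(OC)c3)cc(Br)cc2O1
F4 | step 1 | methyl 2-(4-bromo-2,6-dimethoxyphenoxy)acetate | COC(=O)COc1c(OC)cc(Br)cc1OC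
F0 | step 5 | none | none
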